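**Retrosynthetic overview**
1. The target is two isoliquiritigenin (C15 chalcone) units joined through the dihydrofuran ring. Cutting O1–C2 and C3–C3a of that ring gives two molecules of the same chalcone 3.
2. Enabling feature: the 4-hydroxycinnamoyl unit in each half (phenol O, the ring carbon ortho to it, Cα and Cβ of the enone). Its phenoxyl radical has spin at O, at the ortho carbon and at Cα, so one half supplies O–C(ortho) and the other Cα–Cβ.
3. Handle for asymmetry: the 2'-hydroxyaryl ketone (O–C=C–C=O) next to Cα binds a chiral BINOL boron in a temporary six-membered chelate ring.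
4. Forward: Claisen–Schmidt condensation gives 3; an Ag2O oxidative (3+2) dehydrodimerisation of the boron chelate closes the dihydrofuran ring with both stereocentres; hydrolysis removes boron.
5. Ring order: the benzene rings are bought; the two boron chelate rings go on first, the dihydrofuran ring is closed in the key step, the chelate rings come off last.

Key step: step 2

Remark: which antipode of BINOL leads to the (2S,3S) series cannot be derived with certainty; (R)-BINOL is assumed by analogy with cycloadditions of such chelates, and (S)-BINOL would be used in the unchanged route if a pilot run shows the opposite sense.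
Remark: a plain SMILES string cannot carry the biaryl axis; it is (R) in 4, 6, 7 and 8 as named, and [B-]–[O+]=C stands for the dative ketone-to-boron bond.
Remark: 9 carries an acidic H at C3 and a free 4-hydroxyphenyl group at C2, so it is assumed to hold its configuration only at pH 7 or below; everything after the coupling is kept neutral to slightly acidic.

**Step 1**
Reactants: 1 2,4-dihydroxyacetophenone; 2 4-hydroxybenzaldehyde
Product: 3 isoliquiritigenin, (E)-1-(2,4-dihydroxyphenyl)-3-(4-hydroxyphenyl)prop-2-en-1-one
Conditions: KOH (50% aq.), EtOH, 50 °C; then 2 M HCl, 0 °C, to pH 4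
Reagents that add atoms: none
Why: Claisen–Schmidt condensation, in which the methyl ketone enolate adds to the non-enolisable aldehyde and E1cB loss of water gives the conjugated enone with the thermodynamically preferred (E) geometry.

**Step 2**
Reactants: 3 isoliquiritigenin (two molecules per molecule of product); 4 (R)-BINOL; 5 trimethyl borate
Product: 8 bis[(R)-BINOL spiroborate] of the (2S,3S)-trans-dihydrobenzofuran dimer, via chalcone spiroborate 6 (not isolated), via quinone methide 7 (not isolated)
Conditions: (R)-BINOL (1 equiv), B(OMe)3 (1 equiv), 4 Å MS, toluene/THF, 65 °C (MeOH distilled off), evaporate; then Ag2O (0.55 equiv per chalcone), 4 Å MS, CH2Cl2/acetone, 0 °C, dark; filter through Celite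
Reagents that add atoms: (R)-BINOL, Oc1ccc2ccccc2c1-c1c(O)ccc2ccccc12; trimethyl borate, COB(OC)OC
Why: Proposed new method: borate exchange ties each chalcone through its 2'-O and its C=O to an (R)-BINOL boron (6), Ag2O then removes one hydrogen atom from the 4-OH of each chelate, and the two phenoxyl radicals, which carry spin at O, at the ring carbon ortho to O and at Cα, join Cα of one to the ortho carbon of the other. Rearomatisation of the arylated ring leaves a p-quinone methide at Cβ (7), which the neighbouring phenol oxygen closes by a 5-exo-trig oxa-1,6-addition, so the dihydrofuran ring is the only ring made and both of its new bonds arise in one operation. The closest known reaction types are the silver oxide dehydrodimerisation of 4-hydroxycinnamates and 4-hydroxystilbenes to trans-2-aryl-2,3-dihydrobenzofurans and the asymmetric Diels–Alder reactions of 2'-hydroxychalcones held in chiral BINOL borate chelates, where a naphthyl ring screens one face of the Cα=Cβ unit; the new element is the use of that chelate to steer a radical coupling. C3 should be set in the C–C coupling by the boron-bound BINOL, which sits three bonds from Cα and leaves one face open, and C2 should follow from C3 because the ring closes with the 4-hydroxyphenyl group anti to the bulky chelated aroyl group, while any cis isomer can re-open to the quinone methide and drain to trans. The step needs oxidation at the 4-OH and not at the resorcinol oxygens, which is secured because 2'-O is bound to boron and 4'-OH lies para to the boron-activated carbonyl, and it needs Cα–C(ortho) coupling in preference to Cα–Cα coupling, which the two bulky chelates should disfavour.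

**Step 3**
Reactants: 8 bis[(R)-BINOL spiroborate] of the (2S,3S)-trans-dihydrobenzofuran dimer
Product: 9 (E)-1-(2,4-dihydroxyphenyl)-3-[(2S,3S)-3-(2,4-dihydroxybenzoyl)-2-(4-hydroxyphenyl)-2,3-dihydro-1-benzofuran-5-yl]prop-2-en-1-one
Conditions: THF, pH 6 phosphate buffer (NaH2PO4/Na2HPO4), 0 °C to rt; EtOAc; C18 chromatography (MeCN/H2O, 0.1% HCO2H)
Reagents that add atoms: none
Why: Hydrolysis of aryl borate esters, in which water cleaves only the B–O bonds at near-neutral pH, so the acidic C3–H and the C2–O bond are not touched and both stereocentres should be kept.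

**Compound list**
1 | 2,4-dihydroxyacetophenone | CC(=O)c1ccc(O)cc1O | starting material
2 | 4-hydroxybenzaldehyde | O=Cc1ccc(O)cc1 | starting material
3 | isoliquiritigenin, (E)-1-(2,4-dihydroxyphenyl)-3-(4-hydroxyphenyl)prop-2-en-1-one | O=C(/C=C/c1ccc(O)cc1)c1ccc(O)cc1O | intermediate
4 | (R)-BINOL, (R)-1,1'-binaphthalene-2,2'-diol | Oc1ccc2ccccc2c1-c1c(O)ccc2ccccc12 | starting material
5 | trimethyl borate | COB(OC)OC | starting material
6 | (R)-BINOL spiroborate of isoliquiritigenin: tetracoordinate boron bound to both BINOL oxygens, to the 2'-phenolate oxygen and datively to the ketone oxygen (six-membered chelate ring); (E)-alkene; 4-OH and 4'-OH free | Oc1ccc(/C=C/C2=[O+][B-]3(Oc4cc(O)ccc24)Oc2ccc4ccccc4c2-c2c(O3)ccc4ccccc24)cc1 | intermediate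
7 | C–C coupled p-quinone methide, bis[(R)-BINOL spiroborate]: the former Cα of one chalcone, now an (R)-configured CH that carries the chelated aroyl group and the (4-oxocyclohexa-2,5-dienylidene)methyl group, is bonded to C3 of the 4-hydroxyphenyl ring of the second, (E)-configured chelated chalcone | C1(=[O+][B-]2(Oc3cc(O)ccc13)Oc1ccc3ccccc3c1-c1c(O2)ccc3ccccc13)/C=C/c1ccc(O)c(c1)[C@H](C4(=[O+][B-]5(Oc6cc(O)ccc46)Oc4ccc6ccccc6c4-c4c(O5)ccc6ccccc46))C=C4C=CC(=O)C=C4 | intermediate
8 | bis[(R)-BINOL spiroborate] of the (2S,3S)-trans-dihydrobenzofuran dimer: boron chelates on the 2-hydroxyaroyl groups at C3 and on the (E)-enone at C5; the 4-hydroxyphenyl group at C2 is free | C1(=[O+][B-]2(Oc3cc(O)ccc13)Oc1ccc3ccccc3c1-c1c(O2)ccc3ccccc13)/C=C/c1ccc2c(c1)[C@H](C4(=[O+][B-]5(Oc6cc(O)ccc46)Oc4ccc6ccccc6c4-c4c(O5)ccc6ccccc46))[C@@H](c1ccc(O)cc1)O2 | intermediate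
9 | (E)-1-(2,4-dihydroxyphenyl)-3-[(2S,3S)-3-(2,4-dihydroxybenzoyl)-2-(4-hydroxyphenyl)-2,3-dihydro-1-benzofuran-5-yl]prop-2-en-1-one (trans) | O=C(/C=C/c1ccc2c(c1)[C@H](C(=O)c1ccc(O)cc1O)[C@@H](c1ccc(O)cc1)O2)c1ccc(O)cc1O | target

**Step count and risks**
Total step count: 3. Longest linear sequence: 3 steps (1 and 2 to 3, then 8, then 9).

Steps most likely to fail:

Step 2 (proposed new method). The facial selectivity at Cα in the radical coupling may be poor. The two free phenols may scramble the ligands on boron, so that no single chelate is present. Coupling may also run through other positions, or the product may be oxidised further. The fallback uses known chemistry, sets out from 3 and comes back at 9. Compound 3 is dimerised without boron by Ag2O in acetone/CH2Cl2 at rt, the dehydrodimerisation known for 4-hydroxycinnamates and 4-hydroxystilbenes. This should give the trans-dihydrobenzofuran as the racemate, that is 9 together with its (2R,3R)-antipode F1. The two are separated by preparative HPLC on an amylose tris(3,5-dimethylphenylcarbamate) phase. The (2S,3S) fraction is identified by electronic circular dichroism against calculation and is 9.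

Step 3. The configuration may erode by ring opening during hydrolysis and chromatography, either by loss of the C3 proton with expulsion of the ring oxygen from C2 or by quinone-methide formation from the free 4-hydroxyphenyl group. The polyphenol may also separate poorly from BINOL. The fallback sets out from 8 and comes back at 9. Compound 8 is cleaved by methanolysis (MeOH, rt; the boron leaves as volatile B(OMe)3 with the solvent). The residue is peracetylated (Ac2O, pyridine, 0 °C) to the dihydrobenzofuran pentaacetate F2, while the liberated ligand is converted alongside into (R)-BINOL diacetate F3. F2 can no longer form a quinone methide and is purified on silica. Its five aryl acetates are then removed with NH4OAc in MeOH/H2O at rt to return 9.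

Step 1. Conversion may stall because ketone and aldehyde are both present as phenoxides, and the 2'-hydroxychalcone may close to the flavanone on acidification. The fallback sets out from 1 and 2 and comes back at 3. Compound 1 is treated with MOMCl and K2CO3 in acetone to give 1-[2-hydroxy-4-(methoxymethoxy)phenyl]ethanone F4; the hydrogen-bonded 2-OH stays free. Compound 2 is treated with MOMCl and iPr2NEt in CH2Cl2 to give 4-(methoxymethoxy)benzaldehyde F5. Claisen–Schmidt condensation (KOH, EtOH, rt) gives the bis-MOM chalcone F6, and 2 M HCl in MeOH at 50 °C removes both MOM groups to return 3.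

**Further compounds**
F1 | step 2 | (2R,3R)-antipode of 9, (E)-1-(2,4-dihydroxyphenyl)-3-[(2R,3R)-3-(2,4-dihydroxybenzoyl)-2-(4-hydroxyphenyl)-2,3-dihydro-1-benzofuran-5-yl]prop-2-en-1-one | O=C(/C=C/c1ccc2c(c1)[C@@H](C(=O)c1ccc(O)cc1O)[C@H](c1ccc(O)cc1)O2)c1ccc(O)cc1O
F2 | step 3 | pentaacetate of 9, (2S,3S)-trans, (E) | O=C(/C=C/c1ccc2c(c1)[C@H](C(=O)c1ccc(OC(C)=O)cc1OC(C)=O)[C@@H](c1ccc(OC(C)=O)cc1)O2)c1ccc(OC(C)=O)cc1OC(C)=O
F3 | step 3 | (R)-BINOL diacetate, (R)-1,1'-binaphthalene-2,2'-diyl diacetate | CC(=O)Oc1ccc2ccccc2c1-c1c(OC(C)=O)ccc2ccccc12
F4 | step 1 | 1-[2-hydroxy-4-(methoxymethoxy)phenyl]ethanone | CC(=O)c1ccc(OCOC)cc1O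
F5 | step 1 | 4-(methoxymethoxy)benzaldehyde | O=Cc1ccc(OCOC)cc1
F6 | step 1 | (E)-1-[2-hydroxy-4-(methoxymethoxy)phenyl]-3-[4-(methoxymethoxy)phenyl]prop-2-en-1-one | O=C(/C=C/c1ccc(OCOC)cc1)c1ccc(OCOC)cc1O
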